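Chromanone numbering is used throughout. Ring B = O1, C2, C3, C4(=O), C4a, C8a. Ring A = C4a, C5(OH), C6(side chain), C7(=O), C8(quaternary), C8a.
Last disconnection: the C8 prenyl group is moved back onto the carboxyl oxygen of the side chain. An O-to-C prenyl shift under a chiral palladium catalyst sets C8 and starts from an aromatic 5,7-dihydroxychromanone prenyl ester.
Key disconnection: ring A is cut at C7–C8 and C5–C6. The four-carbon piece C8–C8a–C4a–C5 is an acetoacetate unit carried by a ring B dihydropyranone acid chloride. The two-carbon piece C7–C6 is one CH2–C(=O) arm of a 3-propylglutarate, activated as its S-phenyl thioester.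
Enabling feature: C7, C6 and the hexanoic acid chain on C6 together form a 3-propylglutaric acid. The 1,3,5-oxygen pattern of ring A makes C5 and C7 acyl carbons and C6 and C8 enolate carbons. The oxygen on C8a is locked as O1 of ring B, so only carbon C8 can close the ring.
Ring order: ring B first, ring A second (key step), dearomatisation last. C2/C3 come from an Evans syn aldol, the lavandulyl centre from a deconjugative Evans alkylation, the side-chain centre from desymmetrisation of 3-propylglutaric anhydride with prenyl alcohol, and C8 from the catalyst.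

Key step: step 16

Assumption: quinidine is taken to give the (S)-hemiester (by analogy with the opposite sense known for quinine on 3-alkylglutaric anhydrides), and the (R,R)-ligand is taken to give (R)-C8; if either sense is the reverse, quinine or the (S,S)-ligand is used and nothing else changes.

Step 1
Reactants: 1 (S)-4-benzyl-1,3-oxazolidin-2-one; 2 3-methylbut-2-enoyl chloride
Product: 3 (S)-4-benzyl-3-(3-methylbut-2-enoyl)-1,3-oxazolidin-2-one
Conditions: n-BuLi, THF, −78 °C; then 2, −78 → 0 °C
Reagents that add atoms: none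
Why: N-acylation of the lithiated oxazolidinone with an acid chloride is the standard way to load an Evans auxiliary.

Step 2
Reactants: 3 (S)-4-benzyl-3-(3-methylbut-2-enoyl)-1,3-oxazolidin-2-one; 4 1-bromo-3-methylbut-2-ene (prenyl bromide)
Product: 5 (S)-4-benzyl-3-[(2S)-5-methyl-2-(prop-1-en-2-yl)hex-4-enoyl]-1,3-oxazolidin-2-one
Conditions: NaN(SiMe3)2, THF, −78 °C; then 4, −78 → −20 °C
Reagents that add atoms: none
Why: In this deconjugative Evans alkylation, γ-deprotonation gives the chelated Z-dienolate, which should react at its α-carbon on the face opposite the benzyl group and so set the lavandulyl stereocentre as S.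

Step 3
Reactants: 5 (S)-4-benzyl-3-[(2S)-5-methyl-2-(prop-1-en-2-yl)hex-4-enoyl]-1,3-oxazolidin-2-one
Product: 6 (S)-lavandulol, (2S)-5-methyl-2-(prop-1-en-2-yl)hex-4-en-1-ol
Conditions: LiBH4, H2O (1 equiv), Et2O, 0 °C
Reagents that add atoms: none
Why: Reductive removal of the auxiliary with borohydride attacks only the exocyclic imide carbonyl and leaves the stereocentre and both alkenes untouched.

Step 4
Reactants: 6 (S)-lavandulol
Product: 7 (S)-lavandulyl iodide, (2S)-1-iodo-5-methyl-2-(prop-1-en-2-yl)hex-4-ene
Conditions: I2, PPh3, imidazole, CH2Cl2, 0 °C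
Reagents that add atoms: iodine, II
Why: This Appel-type iodination takes place at the primary carbinol carbon under neutral conditions, so the adjacent stereocentre is not involved.

Step 5
Reactants: 7 (S)-lavandulyl iodide; 8 tert-butyl acetoacetate
Product: 9 tert-butyl (6S)-9-methyl-3-oxo-6-(prop-1-en-2-yl)dec-8-enoate
Conditions: 8, NaH then n-BuLi, THF, 0 °C; then 7, 0 °C → rt; 1 M HCl
Reagents that add atoms: none
Why: The acetoacetate dianion is alkylated only at its more reactive terminal carbanion, which displaces the primary iodide by SN2 and joins the four carbons of the future C8–C8a–C4a–C5 unit to the lavandulyl group.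

Step 6
Reactants: 10 (S)-4-benzyl-3-propanoyl-1,3-oxazolidin-2-one; 11 acetaldehyde
Product: 12 (S)-4-benzyl-3-[(2S,3R)-3-hydroxy-2-methylbutanoyl]-1,3-oxazolidin-2-one
Conditions: Bu2BOTf, Et3N, CH2Cl2, −78 → 0 °C; 11, −78 °C; then H2O2, MeOH, pH 7 buffer
Reagents that add atoms: none
Why: In the Evans syn aldol reaction, the Z-boron enolate reacts through a Zimmerman–Traxler chair whose face is fixed by the auxiliary, which sets both stereocentres (2S,3R; the future C3 and C2) in one event.

Step 7
Reactants: 12 (S)-4-benzyl-3-[(2S,3R)-3-hydroxy-2-methylbutanoyl]-1,3-oxazolidin-2-one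
Product: 13 (S)-4-benzyl-3-[(2S,3R)-3-(tert-butyldimethylsilyloxy)-2-methylbutanoyl]-1,3-oxazolidin-2-one
Conditions: t-BuMe2SiOTf, 2,6-lutidine, CH2Cl2, 0 °C
Reagents that add atoms: tert-butyldimethylsilyl triflate, CC(C)(C)[Si](C)(C)OS(=O)(=O)C(F)(F)F
Why: Silylation of the secondary alcohol with the silyl triflate and a hindered base is routine and prevents retro-aldol and lactone formation in the next steps.

Step 8
Reactants: 13 (S)-4-benzyl-3-[(2S,3R)-3-(tert-butyldimethylsilyloxy)-2-methylbutanoyl]-1,3-oxazolidin-2-one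
Product: 14 (2S,3R)-3-(tert-butyldimethylsilyloxy)-2-methylbutanoic acid
Conditions: LiOH, H2O2, THF/H2O, 0 °C; Na2SO3; 1 M HCl
Reagents that add atoms: hydrogen peroxide, OO
Why: Hydroperoxide attacks the exocyclic imide carbonyl selectively and is too weakly basic to epimerise the α-carbon, which is the standard hydrolytic removal of the auxiliary.

Step 9
Reactants: 14 (2S,3R)-3-(tert-butyldimethylsilyloxy)-2-methylbutanoic acid; 9 tert-butyl (6S)-9-methyl-3-oxo-6-(prop-1-en-2-yl)dec-8-enoate
Product: 16 tert-butyl (6S)-2-[(2S,3R)-3-(tert-butyldimethylsilyloxy)-2-methylbutanoyl]-9-methyl-3-oxo-6-(prop-1-en-2-yl)dec-8-enoate (enolised tricarbonyl, C2 not defined), via acid chloride 15 (not isolated)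
Conditions: 14, 1-chloro-N,N,2-trimethylprop-1-en-1-amine, CH2Cl2, 0 °C; then 9, MgCl2, pyridine, CH2Cl2, 0 °C → rt
Reagents that add atoms: none
Why: The chloroenamine makes the acid chloride under neutral conditions without β-elimination or epimerisation, and the magnesium chelate of the β-keto ester is then acylated on carbon, a standard magnesium-mediated C-acylation of 1,3-dicarbonyl compounds.

Step 10
Reactants: 16 tert-butyl (6S)-2-[(2S,3R)-3-(tert-butyldimethylsilyloxy)-2-methylbutanoyl]-9-methyl-3-oxo-6-(prop-1-en-2-yl)dec-8-enoate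
Product: 17 tert-butyl (2R,3S)-2,3-dimethyl-6-[(3S)-6-methyl-3-(prop-1-en-2-yl)hept-5-en-1-yl]-4-oxo-3,4-dihydro-2H-pyran-5-carboxylate
Conditions: HF (48 % aq.), MeCN, 0 °C → rt
Reagents that add atoms: none
Why: Desilylation frees the hydroxyl, which adds to the chain ketone (six-membered hemiketal) and loses water, the known cyclodehydration of δ-hydroxy-1,3-diketones to 2,3-dihydropyran-4-ones; neither the C–O bond nor the α-carbon of the aldol unit is broken, so the syn aldol becomes the cis-(2R,3S)-dimethyl ring B, and the bulky tert-butyl ester disfavours the competing lactonisation.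

Step 11
Reactants: 17 tert-butyl (2R,3S)-2,3-dimethyl-6-[(3S)-6-methyl-3-(prop-1-en-2-yl)hept-5-en-1-yl]-4-oxo-3,4-dihydro-2H-pyran-5-carboxylate
Product: 18 (2R,3S)-2,3-dimethyl-6-[(3S)-6-methyl-3-(prop-1-en-2-yl)hept-5-en-1-yl]-4-oxo-3,4-dihydro-2H-pyran-5-carboxylic acid
Conditions: Me3SiOTf, 2,6-lutidine, CH2Cl2, 0 °C; then pH 5 buffer
Reagents that add atoms: none
Why: The silyl triflate with a hindered base cleaves tert-butyl esters through the silyl ester without protic acid, which spares the two acid-sensitive alkenes, and the acid cannot decarboxylate because its α-carbon is part of the ring alkene.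

Step 12
Reactants: 18 (2R,3S)-2,3-dimethyl-6-[(3S)-6-methyl-3-(prop-1-en-2-yl)hept-5-en-1-yl]-4-oxo-3,4-dihydro-2H-pyran-5-carboxylic acid
Product: 19 (2R,3S)-2,3-dimethyl-6-[(3S)-6-methyl-3-(prop-1-en-2-yl)hept-5-en-1-yl]-4-oxo-3,4-dihydro-2H-pyran-5-carbonyl chloride
Conditions: 1-chloro-N,N,2-trimethylprop-1-en-1-amine, CH2Cl2, 0 °C; concentrated and used at once
Reagents that add atoms: 1-chloro-N,N,2-trimethylprop-1-en-1-amine, CC(C)=C(Cl)N(C)C
Why: The chloroenamine converts acids into acid chlorides without liberating HCl or needing a base, so neither the alkenes nor the base-sensitive C3 centre of ring B is put at risk.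

Step 13
Reactants: 20 3-propylpentanedioic acid (3-propylglutaric acid)
Product: 21 4-propyloxane-2,6-dione (3-propylglutaric anhydride)
Conditions: Ac2O, reflux; distillation
Reagents that add atoms: none
Why: Dehydration of a glutaric acid to its six-membered cyclic anhydride with acetic anhydride is a routine reaction.

Step 14
Reactants: 21 4-propyloxane-2,6-dione; 22 3-methylbut-2-en-1-ol (prenyl alcohol)
Product: 23 (3S)-5-[(3-methylbut-2-en-1-yl)oxy]-5-oxo-3-propylpentanoic acid
Conditions: quinidine (1.1 equiv), toluene, −55 °C; 1 M HCl wash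
Reagents that add atoms: none
Why: In this cinchona-alkaloid-mediated desymmetrising alcoholysis of a prochiral 3-alkylglutaric anhydride, a reaction known with allylic alcohols, the quinuclidine nitrogen activates the alcohol by general-base catalysis and the alkaloid directs it to one enantiotopic carbonyl group, which sets the side-chain stereocentre and also installs the prenyl group needed in step 17.

Step 15
Reactants: 23 (3S)-5-[(3-methylbut-2-en-1-yl)oxy]-5-oxo-3-propylpentanoic acid; 24 benzenethiol
Product: 25 3-methylbut-2-en-1-yl (3R)-5-oxo-5-(phenylsulfanyl)-3-propylpentanoate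
Conditions: DCC, DMAP (cat.), CH2Cl2, 0 °C → rt
Reagents that add atoms: none
Why: Steglich-type thioesterification activates only the free carboxyl group and does not touch the β-stereocentre, whose descriptor changes to R only because of the priority of sulfur.

Step 16
Reactants: 25 3-methylbut-2-en-1-yl (3R)-5-oxo-5-(phenylsulfanyl)-3-propylpentanoate; 19 (2R,3S)-2,3-dimethyl-6-[(3S)-6-methyl-3-(prop-1-en-2-yl)hept-5-en-1-yl]-4-oxo-3,4-dihydro-2H-pyran-5-carbonyl chloride
Product: 29 3-methylbut-2-en-1-yl (3R)-3-{(2R,3S)-5,7-dihydroxy-2,3-dimethyl-8-[(2R)-5-methyl-2-(prop-1-en-2-yl)hex-4-en-1-yl]-4-oxo-3,4-dihydro-2H-chromen-6-yl}hexanoate, via lithium thioester enolate 26 (not isolated), via acyl vinylketene 27 (not isolated), via chelated lithium dienolate 28 (not isolated)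
Conditions: 25, LiN(SiMe3)2 (2.1 equiv), THF, −78 °C; 19 in THF, −78 °C; LiN(SiMe3)2 (1.1 equiv), −78 → 0 °C; AcOH
Reagents that add atoms: none
Why: Proposed new method: LiN(SiMe3)2 converts 25 chemoselectively into its lithium enolate 26 (the thioester α-CH2 is far more acidic than the α-CH2 of the prenyl ester) and strips HCl from 19 by 1,4-elimination to the acyl vinylketene 27; C-acylation of 26 at the ketene carbon makes the C5–C6 bond and gives dienolate 28, whose γ-carbon C8 attacks the thioester carbonyl C7, expels thiophenolate and makes the C7–C8 bond, after which the cyclohexenedione tautomerises irreversibly to the phloroglucinol ring of 29. The closest known reaction types are the anionic [4+2] annulations of the Staunton–Weinreb and Hauser–Kraus kind (carbanion attack followed by Dieckmann closure), the lithium ynolate–vinylketene benzannulation to resorcinols, and the biomimetic Claisen cyclisation of polyketide thioesters to acylphloroglucinols. Ring A closes in the favoured 6-(enolendo)-exo-trig mode, and if thiophenolate leaves first by E1cB, the resulting 3-oxidodienylketene reaches the same product by 6π electrocyclisation. No stereocentre is created (C6 of 28 is sp3 only in passing), and the four existing ones should survive because the side-chain centre is β to the thioester and H-3 of ring B is shielded from the base, the C4 carbonyl being part of an enolate from the moment 28 forms. The step needs C-closure instead of O-closure: the oxygen on C8a is already alkylated as O1 of ring B and cannot lactonise, and lithium chelation between the C5 and C4 oxygens of 28 holds the thioester arm next to the C8a=C8 bond and away from the C4 oxygen, so only C8 can reach C7. The placement of all six substituents of ring A follows from the connectivity of the two partners, so no regiochemical choice arises.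

Step 17
Reactants: 29 3-methylbut-2-en-1-yl (3R)-3-{(2R,3S)-5,7-dihydroxy-2,3-dimethyl-8-[(2R)-5-methyl-2-(prop-1-en-2-yl)hex-4-en-1-yl]-4-oxo-3,4-dihydro-2H-chromen-6-yl}hexanoate
Product: 30 (3R)-3-{(2R,3S,8R)-5-hydroxy-2,3-dimethyl-8-(3-methylbut-2-en-1-yl)-8-[(2R)-5-methyl-2-(prop-1-en-2-yl)hex-4-en-1-yl]-4,7-dioxo-3,4,7,8-tetrahydro-2H-chromen-6-yl}hexanoic acid (target)
Conditions: Pd2(dba)3·CHCl3 (2.5 mol %), (1R,2R)-N,N'-bis[2-(diphenylphosphanyl)benzoyl]cyclohexane-1,2-diamine (7.5 mol %), degassed CH2Cl2, rt
Reagents that add atoms: none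
Why: Proposed new method: zerovalent palladium ionises the prenyl ester to the side-chain carboxylate and a (1,1-dimethylallyl)palladium cation, the carboxylate deprotonates the acidic 7-OH, and the phenoxide attacks the unhindered CH2 terminus through C8 (C6 is shielded by its secondary alkyl group and O-prenylation is reversible under the catalyst), so the ester group becomes the missing prenyl group and the free acid appears in the same isomerisation; the remote stereocentres exert no bias and the chiral pocket of the ligand selects the face of the planar phenoxide, which sets the quaternary C8 as R; the closest known reaction types are the palladium-catalysed asymmetric allylic dearomatisation of phenols and naphthols (Tsuji–Trost type) and the racemic palladium-catalysed dearomative allylation of acylphloroglucinols.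

Compound list
1 | (S)-4-benzyl-1,3-oxazolidin-2-one | O=C1N[C@@H](Cc2ccccc2)CO1 | starting material
2 | 3-methylbut-2-enoyl chloride | CC(C)=CC(=O)Cl | starting material
3 | (S)-4-benzyl-3-(3-methylbut-2-enoyl)-1,3-oxazolidin-2-one | CC(C)=CC(=O)N1[C@@H](Cc2ccccc2)COC1=O | intermediate
4 | 1-bromo-3-methylbut-2-ene | CC(C)=CCBr | starting material
5 | (S)-4-benzyl-3-[(2S)-5-methyl-2-(prop-1-en-2-yl)hex-4-enoyl]-1,3-oxazolidin-2-one | C=C(C)[C@H](CC=C(C)C)C(=O)N1[C@@H](Cc2ccccc2)COC1=O | intermediate
6 | (S)-lavandulol | C=C(C)[C@H](CC=C(C)C)CO | intermediate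
7 | (S)-lavandulyl iodide | C=C(C)[C@H](CC=C(C)C)CI | intermediate
8 | tert-butyl acetoacetate | CC(=O)CC(=O)OC(C)(C)C | starting material
9 | tert-butyl (6S)-9-methyl-3-oxo-6-(prop-1-en-2-yl)dec-8-enoate | C=C(C)[C@H](CC=C(C)C)CCC(=O)CC(=O)OC(C)(C)C | intermediate
10 | (S)-4-benzyl-3-propanoyl-1,3-oxazolidin-2-one | CCC(=O)N1[C@@H](Cc2ccccc2)COC1=O | starting material
11 | acetaldehyde | CC=O | starting material
12 | (S)-4-benzyl-3-[(2S,3R)-3-hydroxy-2-methylbutanoyl]-1,3-oxazolidin-2-one | O[C@H](C)[C@H](C)C(=O)N1[C@@H](Cc2ccccc2)COC1=O | intermediate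
13 | (S)-4-benzyl-3-[(2S,3R)-3-(tert-butyldimethylsilyloxy)-2-methylbutanoyl]-1,3-oxazolidin-2-one | CC(C)(C)[Si](C)(C)O[C@H](C)[C@H](C)C(=O)N1[C@@H](Cc2ccccc2)COC1=O | intermediate
14 | (2S,3R)-3-(tert-butyldimethylsilyloxy)-2-methylbutanoic acid | CC(C)(C)[Si](C)(C)O[C@H](C)[C@H](C)C(=O)O | intermediate
15 | (2S,3R)-3-(tert-butyldimethylsilyloxy)-2-methylbutanoyl chloride | CC(C)(C)[Si](C)(C)O[C@H](C)[C@H](C)C(=O)Cl | intermediate
16 | tert-butyl (6S)-2-[(2S,3R)-3-(tert-butyldimethylsilyloxy)-2-methylbutanoyl]-9-methyl-3-oxo-6-(prop-1-en-2-yl)dec-8-enoate (drawn as triketo tautomer) | CC(C)(C)[Si](C)(C)O[C@H](C)[C@H](C)C(=O)C(C(=O)OC(C)(C)C)C(=O)CC[C@@H](CC=C(C)C)C(C)=C | intermediate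
17 | tert-butyl (2R,3S)-2,3-dimethyl-6-[(3S)-6-methyl-3-(prop-1-en-2-yl)hept-5-en-1-yl]-4-oxo-3,4-dihydro-2H-pyran-5-carboxylate | O=C(OC(C)(C)C)C1=C(CC[C@@H](CC=C(C)C)C(C)=C)O[C@H](C)[C@H](C)C1=O | intermediate
18 | (2R,3S)-2,3-dimethyl-6-[(3S)-6-methyl-3-(prop-1-en-2-yl)hept-5-en-1-yl]-4-oxo-3,4-dihydro-2H-pyran-5-carboxylic acid | O=C(O)C1=C(CC[C@@H](CC=C(C)C)C(C)=C)O[C@H](C)[C@H](C)C1=O | intermediate
19 | (2R,3S)-2,3-dimethyl-6-[(3S)-6-methyl-3-(prop-1-en-2-yl)hept-5-en-1-yl]-4-oxo-3,4-dihydro-2H-pyran-5-carbonyl chloride | O=C(Cl)C1=C(CC[C@@H](CC=C(C)C)C(C)=C)O[C@H](C)[C@H](C)C1=O | intermediate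
20 | 3-propylpentanedioic acid | CCCC(CC(=O)O)CC(=O)O | starting material
21 | 4-propyloxane-2,6-dione | CCCC1CC(=O)OC(=O)C1 | intermediate
22 | 3-methylbut-2-en-1-ol | CC(C)=CCO | starting material
23 | (3S)-5-[(3-methylbut-2-en-1-yl)oxy]-5-oxo-3-propylpentanoic acid | OC(=O)C[C@H](CCC)CC(=O)OCC=C(C)C | intermediate
24 | benzenethiol | Sc1ccccc1 | starting material
25 | 3-methylbut-2-en-1-yl (3R)-5-oxo-5-(phenylsulfanyl)-3-propylpentanoate | O=C(Sc1ccccc1)C[C@H](CCC)CC(=O)OCC=C(C)C | intermediate
26 | lithium enolate of thioester 25 (enolate geometry immaterial) | [Li]OC(Sc1ccccc1)=C[C@H](CCC)CC(=O)OCC=C(C)C | intermediate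
27 | acyl vinylketene from 19: (2R,3S)-2,3-dimethyl-5-(oxomethylidene)oxan-4-one carrying a (Z)-6-alkylidene group (lavandulyl centre unchanged) | O=C=C1/C(=C/C[C@@H](CC=C(C)C)C(C)=C)O[C@H](C)[C@H](C)C1=O | intermediate
28 | lithium dienolate from 26 and 27, chelated between the C5 and C4 oxygens (C6 sp3, not defined) | [Li]O/C(C(C(=O)Sc2ccccc2)[C@H](CCC)CC(=O)OCC=C(C)C)=C1/C(=C/C[C@@H](CC=C(C)C)C(C)=C)O[C@H](C)[C@H](C)C1=O | intermediate
29 | 3-methylbut-2-en-1-yl (3R)-3-{(2R,3S)-5,7-dihydroxy-2,3-dimethyl-8-[(2R)-5-methyl-2-(prop-1-en-2-yl)hex-4-en-1-yl]-4-oxo-3,4-dihydro-2H-chromen-6-yl}hexanoate | C=C(C)[C@H](CC=C(C)C)Cc1c(O)c([C@H](CCC)CC(=O)OCC=C(C)C)c(O)c2c1O[C@H](C)[C@H](C)C2=O | intermediate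
30 | (3R)-3-{(2R,3S,8R)-5-hydroxy-2,3-dimethyl-8-(3-methylbut-2-en-1-yl)-8-[(2R)-5-methyl-2-(prop-1-en-2-yl)hex-4-en-1-yl]-4,7-dioxo-3,4,7,8-tetrahydro-2H-chromen-6-yl}hexanoic acid | C=C(C)[C@H](CC=C(C)C)C[C@@]1(CC=C(C)C)C(=O)C([C@H](CCC)CC(=O)O)=C(O)C2=C1O[C@H](C)[C@H](C)C2=O | target

Total step count: 17. Longest linear sequence: 11 steps (steps 1–5, 9–12, 16, 17).

Steps most likely to fail

1. Step 16.
What may go wrong: the cascade may stall at the stage of the β-keto thioester enolate. It may close through the C4 oxygen instead of through C8. It may lose material by self-condensation of the vinylketene. It may also erode the cis relationship in ring B by deprotonation at C3.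
Fallback: the two bonds are made in two separate known reactions, setting out from acid 18 and thioester 25. DCC and 1H-benzotriazole convert 18 into the N-acylbenzotriazole F1. A crossed Claisen condensation by soft enolisation of 25 (MgBr2·OEt2, i-Pr2NEt, CH2Cl2, rt) acylates the thioester α-carbon with F1 and gives the isolable β-keto thioester F2, which contains the C5–C6 bond. CF3CO2Ag then abstracts thiophenolate from F2 at room temperature. The acylketene set free closes onto C8 through its dienol, as in the last stage of vinylketene benzannulations, and forms the C7–C8 bond. Tautomerisation brings the sequence back to 29.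

2. Step 17.
What may go wrong: ionisation of the trisubstituted allyl ester may be slow, facial selectivity at C8 may be poor, or prenylation may end on oxygen or on C6.
Fallback: this uses classical chemistry of acylphloroglucinols and sets out from 29. Pd(PPh3)4 and morpholine remove the prenyl ester to give the free aromatic acid F3. Its lithium salt (LiN(SiMe3)2, toluene, −20 °C) is C-alkylated at C8 with prenyl bromide 4 in an alkylative dearomatisation. This should give 30 together with its C8 epimer F4. The two are diastereomers and are separated by preparative HPLC, which brings the route back to 30.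

3. Step 14.
What may go wrong: discrimination between the two enantiotopic carbonyl groups may be too low with the bulkier allylic alcohol.
Fallback: resolution replaces asymmetric induction, setting out from 21 and 22. DMAP-catalysed opening of the anhydride gives the racemic hemiester F5. Fractional crystallisation of its salt with 1-phenylethylamine (enantiomer chosen to crystallise with the S hemiester) gives the diastereomerically pure ammonium salt F6. Acidification returns to 23.

Further compounds
F1 | step 16 | 1-{(2R,3S)-2,3-dimethyl-6-[(3S)-6-methyl-3-(prop-1-en-2-yl)hept-5-en-1-yl]-4-oxo-3,4-dihydro-2H-pyran-5-carbonyl}-1H-benzotriazole | O=C(n1nnc2ccccc12)C3=C(CC[C@@H](CC=C(C)C)C(C)=C)O[C@H](C)[C@H](C)C3=O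
F2 | step 16 | β-keto thioester: 3-methylbut-2-en-1-yl (3R)-3-propyl-5-oxo-5-(phenylsulfanyl)pentanoate acylated at C4 by the pyranone carbonyl group of 18 (C4 not defined) | O=C(Sc1ccccc1)C([C@H](CCC)CC(=O)OCC=C(C)C)C(=O)C2=C(CC[C@@H](CC=C(C)C)C(C)=C)O[C@H](C)[C@H](C)C2=O
F3 | step 17 | (3R)-3-{(2R,3S)-5,7-dihydroxy-2,3-dimethyl-8-[(2R)-5-methyl-2-(prop-1-en-2-yl)hex-4-en-1-yl]-4-oxo-3,4-dihydro-2H-chromen-6-yl}hexanoic acid | C=C(C)[C@H](CC=C(C)C)Cc1c(O)c([C@H](CCC)CC(=O)O)c(O)c2c1O[C@H](C)[C@H](C)C2=O
F4 | step 17 | (8S)-epimer of 30 | C=C(C)[C@H](CC=C(C)C)C[C@]1(CC=C(C)C)C(=O)C([C@H](CCC)CC(=O)O)=C(O)C2=C1O[C@H](C)[C@H](C)C2=O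
F5 | step 14 | racemic 5-[(3-methylbut-2-en-1-yl)oxy]-5-oxo-3-propylpentanoic acid | OC(=O)CC(CCC)CC(=O)OCC=C(C)C
F6 | step 14 | 1-phenylethylammonium (3S)-5-[(3-methylbut-2-en-1-yl)oxy]-5-oxo-3-propylpentanoate (amine drawn without its configuration) | [O-]C(=O)C[C@H](CCC)CC(=O)OCC=C(C)C.CC([NH3+])c1ccccc1
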